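Late in the summer run, from 1.67 d on, double product stays between 23% and 27%, though mono adduct and free reagent stand beside it. That looks like a balance, so here is my reckoning, in fractions of the substrate charged.

| flask | substrate | reagent | remark | time |
|---|---|---|---|---|
| summer | 0.75 M | 1.5 equiv | run made earlier |  |
| flask | 1.5 M | 1.50 equiv |  | 10 d |
summer run (percent of the substrate charged)

| time / d | substrate / % | mono adduct / % | double product / % |
|---|---|---|---|
| 0.417 | 18 | 31 | 22 |
| 0.833 | 9 | 41 | 24 |
| 1.25 | 6 | 53 | 24 |
| 1.67 | 4 | 61 | 27 |
| 2.00 | 6 | 62 | 23 |
| 2.50 | 5 | 63 | 24 |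
| 3.00 | 2 | 70 | 24 |

(each reading ± 1.5 percentage points)

* amount of substrate at 10 d, in percent of the substrate charged
* amount of mono adduct at 10 d, in percent of the substrate charged
* amount of double product at 10 d, in percent of the substrate charged

First, how late is 10 d? In the summer run the readings' shortfall from the full charge falls from 29.0% to 4.00%, a half-life of about 0.904 d. That is far shorter than the time, so I set substrate and shortfall to nil: M + D = 1.

Next, suppose each reagent taken up frees one by-product, and let the shortfall hold no reagent. Then:

u = M + 2D,  r = 1.5 − u,  Q = D·u / (M·r)

In the summer run at 3.00 d, r is 0.320 and Q is 1.26.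

One row is the weak link, so take the last four: 1.45, 0.954, 1.08 and 1.26. Their mean is 1.19: this is Q, the reaction quotient, double product times reagent taken over mono adduct times reagent free. Concentration cancels in it, so if I take the flask to be at balance by 10 d, its charge of 1.5 M does not enter:

D(1 + D) = Q(1 − D)(0.5 − D)

This gives D = 21.7% and M = 78.3%.

The forecast differs from my reckoning: substrate 0.3%, mono adduct 68% (55% to 76%), double product 31% (23% to 43%). Of double product it says: “It therefore does not come appreciably from finished mono adduct.”

The flask gives substrate 0%, mono adduct 79.1%, double product 20.9%.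

    substrate + reagent → mono adduct + by-product (k = 7.40 × 10⁻⁵ L mol⁻¹ s⁻¹)
    reagent + mono adduct ⇌ double product + by-product (K = 1.10, k = 4.10 × 10⁻⁵ L mol⁻¹ s⁻¹)
    substrate ⇌ dormant form (K = 2.00, k = 0.00280 s⁻¹)

In this flask the slowest mode of the whole flask, as it stands at 10.0 d, has a half-life of 0.749 d, far shorter than the time allowed, and Q counted on the end state is 1.10. In the neighbour flask charged with 0.380 equiv of reagent, free reagent is down to 0.0089% of its charge, substrate stands at 20.7%, double product at 0.00609%, and Q comes to 1.79.

(The runs were computed with made-up constants.)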